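The route rests on cutting the C2–C3 bond of ring C. C2 is a methine on O1 and C3 lies alpha to the C4 ketone, so C3 can act as a rhodium carbenoid and C2 can start as the methylene of an O1 ethyl ether. One enantioselective 1,6 C–H insertion then closes ring C and sets the cis C2/C3 methyl pair. Its precursor is an alpha-methyl diazo ketone on a phloroglucinol core bearing O1 ethyl, O7 methyl and O5 triisopropylsilyl groups. Since C3 epimerises with base, no later step uses free base: C8 iodination, Stille acrylate coupling, rhodium-catalysed phenyl addition, then C6 iodination, Stille prenylation and tin hydroxide ester cleavage.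

Key step: step 5

Assumption: the sense of induction of Rh2(S-PTTL)4 (step 5) and of (S,S)-Ph-bod* (step 8) is assigned by analogy with simpler substrates; if a first run shows the opposite sense, the mirror-image catalyst, equally accessible, is used.

Step 1
Reactants: 1 1-(2,4,6-trihydroxyphenyl)propan-1-one; 2 dimethyl sulfate
Product: 3 1-(2,6-dihydroxy-4-methoxyphenyl)propan-1-one
Conditions: Me2SO4 (1.0 equiv), K2CO3 (1.0 equiv), acetone, reflux
Reagents that add atoms: dimethyl sulfate COS(=O)(=O)OC
Why: Williamson-type O-methylation, in which the hydroxyl para to the acyl group is the most acidic and the only one not held in a hydrogen bond to the ketone, so one equivalent of base and electrophile should alkylate it first.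

Step 2
Reactants: 3 1-(2,6-dihydroxy-4-methoxyphenyl)propan-1-one; 4 iodoethane
Product: 5 1-(2-ethoxy-6-hydroxy-4-methoxyphenyl)propan-1-one
Conditions: EtI (1.1 equiv), K2CO3 (1.2 equiv), acetone, reflux
Reagents that add atoms: iodoethane CCI
Why: Williamson ether synthesis, in which the two ortho phenols of 3 are equivalent and the one left after the first ethylation is locked in a chelate with the carbonyl and reacts far more slowly, so the reaction should stop at the monoether.

Step 3
Reactants: 5 1-(2-ethoxy-6-hydroxy-4-methoxyphenyl)propan-1-one; 6 triisopropylsilyl trifluoromethanesulfonate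
Product: 7 1-[2-ethoxy-4-methoxy-6-(triisopropylsilyloxy)phenyl]propan-1-one
Conditions: TIPSOTf (1.2 equiv), 2,6-lutidine (1.5 equiv), CH2Cl2, 0 °C to rt
Reagents that add atoms: triisopropylsilyl trifluoromethanesulfonate CC(C)[Si](C(C)C)(C(C)C)OS(=O)(=O)C(F)(F)F
Why: O-silylation with a silyl triflate and a hindered pyridine base overcomes the low nucleophilicity of the chelated phenol, and the chosen group has no C–H next to oxygen, is too bulky to migrate to an enolate oxygen in step 4 and later shields C6.

Step 4
Reactants: 7 1-[2-ethoxy-4-methoxy-6-(triisopropylsilyloxy)phenyl]propan-1-one; 8 2,2,2-trifluoroethyl trifluoroacetate; 9 4-acetamidobenzenesulfonyl azide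
Product: 11 2-diazo-1-[2-ethoxy-4-methoxy-6-(triisopropylsilyloxy)phenyl]propan-1-one, via trifluoroacetyl diketone 10 (not isolated)
Conditions: LiHMDS (1.1 equiv), THF, −78 °C; CF3CO2CH2CF3 (1.2 equiv), −78 °C; dilute HCl wash; then 4-acetamidobenzenesulfonyl azide (1.5 equiv), Et3N (1.5 equiv), H2O (1 equiv), MeCN, rt
Reagents that add atoms: 2,2,2-trifluoroethyl trifluoroacetate FC(F)(F)COC(=O)C(F)(F)F (atoms kept only in 10); 4-acetamidobenzenesulfonyl azide CC(=O)Nc1ccc(cc1)S(=O)(=O)N=[N+]=[N-]
Why: Detrifluoroacetylative (deacylative Regitz) diazo transfer, in which Claisen trifluoroacetylation of the lithium enolate activates the alpha carbon, the sulfonyl azide delivers N2 there and the trifluoroacetyl group leaves on the sulfonamide nitrogen, a sequence suited to ethyl ketones that resist direct diazo transfer.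

Step 5
Reactants: 11 2-diazo-1-[2-ethoxy-4-methoxy-6-(triisopropylsilyloxy)phenyl]propan-1-one
Product: 12 (2S,3R)-7-methoxy-2,3-dimethyl-5-(triisopropylsilyloxy)chroman-4-one (cis)
Conditions: Rh2(S-PTTL)4 = dirhodium tetrakis[N-phthaloyl-(S)-tert-leucinate] (1 mol %), toluene, 4 Å molecular sieves, slow addition of 11, −78 to −20 °C
Reagents that add atoms: none
Why: Rh2(S-PTTL)4 expels N2 from 11, and the electrophilic carbenoid at C3 takes up one methylene C–H bond of the O1 ethyl group through a concerted, hydride-transfer-like three-centre transition state, forming C2–C3 and C3–H while the dirhodium core departs. The closest known reaction type is the enantioselective intramolecular C–H insertion of 2-alkoxyaryl alpha-diazo ketones under chiral dirhodium carboxylates, which gives cis-2,3-disubstituted chroman-4-ones. Ring C closes as a six-membered ring by 1,6-insertion (C3, C4, C4a, C8a, O1, C2), the only mode open because the flat aryl ketone tether puts no C–H bond at the 1,5 distance and the oxygen lone pair activates the O–CH2 bonds. C2 is set by the choice between the two enantiotopic methylene hydrogens inside the chiral pocket formed by the four phthalimido walls, with retention at that carbon. C3 is set in the same event, because the metal sits on the face that receives the hydrogen, so the C2 methyl turns to the opposite face where the C3 methyl lies, which gives the cis pair as (2S,3R). Insertion must beat 1,2-hydride migration from the C3 methyl and ylide formation at O1: the bulky carboxylate ligands and low temperature slow the migration, the non-polar solvent disfavours the ylide, O5 carries a silyl group without C–H next to oxygen, the O7 methyl is out of reach, and the neutral medium leaves the kinetic cis product unepimerised.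

Step 6
Reactants: 12 (2S,3R)-7-methoxy-2,3-dimethyl-5-(triisopropylsilyloxy)chroman-4-one; 13 N-iodosuccinimide
Product: 14 (2S,3R)-8-iodo-7-methoxy-2,3-dimethyl-5-(triisopropylsilyloxy)chroman-4-one
Conditions: NIS (1.05 equiv), CF3CO2H (0.1 equiv), MeCN, 0 °C, dark
Reagents that add atoms: N-iodosuccinimide O=C1CCC(=O)N1I
Why: Electrophilic aromatic iodination, in which both free ring positions are activated by three oxygens but C6 is buried between the methoxy and the bulky silyloxy group, so iodine should enter at C8, and the weakly acidic medium does not enolise C3.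

Step 7
Reactants: 14 (2S,3R)-8-iodo-7-methoxy-2,3-dimethyl-5-(triisopropylsilyloxy)chroman-4-one; 15 methyl (E)-3-(tributylstannyl)prop-2-enoate
Product: 16 methyl (E)-3-[(2S,3R)-7-methoxy-2,3-dimethyl-4-oxo-5-(triisopropylsilyloxy)chroman-8-yl]prop-2-enoate
Conditions: Pd2(dba)3 (2.5 mol %), AsPh3 (20 mol %), CuI (10 mol %), NMP, 50 °C
Reagents that add atoms: methyl (E)-3-(tributylstannyl)prop-2-enoate CCCC[Sn](CCCC)(CCCC)/C=C/C(=O)OC
Why: Stille coupling, which needs no base, keeps the E geometry of the vinylstannane and tolerates the ketone and the silyl ether, with the copper salt speeding transmetalation at the doubly ortho-substituted iodide.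

Step 8
Reactants: 16 methyl (E)-3-[(2S,3R)-7-methoxy-2,3-dimethyl-4-oxo-5-(triisopropylsilyloxy)chroman-8-yl]prop-2-enoate; 17 phenylboronic acid
Product: 18 methyl (3R)-3-[(2S,3R)-7-methoxy-2,3-dimethyl-4-oxo-5-(triisopropylsilyloxy)chroman-8-yl]-3-phenylpropanoate
Conditions: [RhCl(C2H4)2]2 (2.5 mol %), (S,S)-Ph-bod* = (1S,4S)-2,5-diphenylbicyclo[2.2.2]octa-2,5-diene (5.5 mol %), aq KOH (5 mol %, equimolar to Rh, to form the hydroxorhodium catalyst), PhB(OH)2 (3 equiv), 1,4-dioxane/H2O, 40 °C
Reagents that add atoms: phenylboronic acid OB(O)c1ccccc1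
Why: Hayashi–Miyaura asymmetric 1,4-addition, in which the phenylrhodium species held by the C2-symmetric diene carbometalates the enoate face left open by the ligand and water protonates the resulting rhodium enolate, so the benzylic centre is set as R under catalyst control, no free hydroxide remains to touch C3, and any minor benzylic epimer is a separable diastereomer.

Step 9
Reactants: 18 methyl (3R)-3-[(2S,3R)-7-methoxy-2,3-dimethyl-4-oxo-5-(triisopropylsilyloxy)chroman-8-yl]-3-phenylpropanoate
Product: 19 methyl (3R)-3-[(2S,3R)-5-hydroxy-7-methoxy-2,3-dimethyl-4-oxochroman-8-yl]-3-phenylpropanoate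
Conditions: HF·pyridine, THF, 0 °C to rt
Reagents that add atoms: none
Why: Fluoride-driven desilylation in an acidic medium, in which formation of the strong Si–F bond frees the phenol, and the absence of basic fluoride protects C3 and the methyl ester.

Step 10
Reactants: 19 methyl (3R)-3-[(2S,3R)-5-hydroxy-7-methoxy-2,3-dimethyl-4-oxochroman-8-yl]-3-phenylpropanoate; 13 N-iodosuccinimide
Product: 20 methyl (3R)-3-[(2S,3R)-5-hydroxy-6-iodo-7-methoxy-2,3-dimethyl-4-oxochroman-8-yl]-3-phenylpropanoate
Conditions: NIS (1.05 equiv), CF3CO2H (0.1 equiv), MeCN, 0 °C, dark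
Reagents that add atoms: N-iodosuccinimide O=C1CCC(=O)N1I
Why: Electrophilic aromatic iodination ortho to the free phenol, where C6 is the only unsubstituted position of the electron-rich ring and the plain phenyl ring is far less reactive.

Step 11
Reactants: 20 methyl (3R)-3-[(2S,3R)-5-hydroxy-6-iodo-7-methoxy-2,3-dimethyl-4-oxochroman-8-yl]-3-phenylpropanoate; 21 tributyl(3-methylbut-2-enyl)stannane
Product: 22 methyl (3R)-3-[(2S,3R)-5-hydroxy-7-methoxy-2,3-dimethyl-6-(3-methylbut-2-enyl)-4-oxochroman-8-yl]-3-phenylpropanoate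
Conditions: Pd(PPh3)4 (5 mol %), tributyl(3-methylbut-2-enyl)stannane (1.5 equiv), degassed DMF, 80 °C
Reagents that add atoms: tributyl(3-methylbut-2-enyl)stannane CCCC[Sn](CCCC)(CCCC)CC=C(C)C
Why: Stille allylation with a prenylstannane, a base-free cross-coupling in which reductive elimination from the allylpalladium intermediate takes place at the less hindered primary terminus and so should give the linear 3-methylbut-2-enyl group.

Step 12
Reactants: 22 methyl (3R)-3-[(2S,3R)-5-hydroxy-7-methoxy-2,3-dimethyl-6-(3-methylbut-2-enyl)-4-oxochroman-8-yl]-3-phenylpropanoate; 23 trimethyltin hydroxide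
Product: 25 (3R)-3-[(2S,3R)-5-hydroxy-7-methoxy-2,3-dimethyl-6-(3-methylbut-2-enyl)-4-oxochroman-8-yl]-3-phenylpropanoic acid (CNP0172137.1), via trimethylstannyl ester 24 (not isolated)
Conditions: Me3SnOH (5 equiv), ClCH2CH2Cl, 70 °C; then brief 0.5 M HCl wash
Reagents that add atoms: trimethyltin hydroxide C[Sn](C)(C)O
Why: Trimethyltin hydroxide ester cleavage, an acyl substitution at the unhindered methyl ester assisted by the Lewis acidic tin under nearly neutral conditions, so C3 is not enolised and the prenyl and phenol pair never meets strong acid that would close a chroman ring.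

Compound list
1 | 1-(2,4,6-trihydroxyphenyl)propan-1-one | CCC(=O)c1c(O)cc(O)cc1O | starting material
2 | dimethyl sulfate | COS(=O)(=O)OC | starting material
3 | 1-(2,6-dihydroxy-4-methoxyphenyl)propan-1-one | CCC(=O)c1c(O)cc(OC)cc1O | intermediate
4 | iodoethane | CCI | starting material
5 | 1-(2-ethoxy-6-hydroxy-4-methoxyphenyl)propan-1-one | CCOc1cc(OC)cc(O)c1C(=O)CC | intermediate
6 | triisopropylsilyl trifluoromethanesulfonate | CC(C)[Si](C(C)C)(C(C)C)OS(=O)(=O)C(F)(F)F | starting material
7 | 1-[2-ethoxy-4-methoxy-6-(triisopropylsilyloxy)phenyl]propan-1-one | CCOc1cc(OC)cc(O[Si](C(C)C)(C(C)C)C(C)C)c1C(=O)CC | intermediate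
8 | 2,2,2-trifluoroethyl trifluoroacetate | FC(F)(F)COC(=O)C(F)(F)F | starting material
9 | 4-acetamidobenzenesulfonyl azide | CC(=O)Nc1ccc(cc1)S(=O)(=O)N=[N+]=[N-] | starting material
10 | 1-[2-ethoxy-4-methoxy-6-(triisopropylsilyloxy)phenyl]-4,4,4-trifluoro-2-methylbutane-1,3-dione (labile alpha centre, not defined) | CCOc1cc(OC)cc(O[Si](C(C)C)(C(C)C)C(C)C)c1C(=O)C(C)C(=O)C(F)(F)F | intermediate
11 | 2-diazo-1-[2-ethoxy-4-methoxy-6-(triisopropylsilyloxy)phenyl]propan-1-one | CCOc1cc(OC)cc(O[Si](C(C)C)(C(C)C)C(C)C)c1C(=O)C(C)=[N+]=[N-] | intermediate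
12 | (2S,3R)-7-methoxy-2,3-dimethyl-5-(triisopropylsilyloxy)chroman-4-one | COc1cc(O[Si](C(C)C)(C(C)C)C(C)C)c2c(c1)O[C@@H](C)[C@@H](C)C2=O | intermediate
13 | N-iodosuccinimide | O=C1CCC(=O)N1I | starting material
14 | (2S,3R)-8-iodo-7-methoxy-2,3-dimethyl-5-(triisopropylsilyloxy)chroman-4-one | COc1cc(O[Si](C(C)C)(C(C)C)C(C)C)c2c(c1I)O[C@@H](C)[C@@H](C)C2=O | intermediate
15 | methyl (E)-3-(tributylstannyl)prop-2-enoate | CCCC[Sn](CCCC)(CCCC)/C=C/C(=O)OC | starting material
16 | methyl (E)-3-[(2S,3R)-7-methoxy-2,3-dimethyl-4-oxo-5-(triisopropylsilyloxy)chroman-8-yl]prop-2-enoate | COC(=O)/C=C/c1c(OC)cc(O[Si](C(C)C)(C(C)C)C(C)C)c2c1O[C@@H](C)[C@@H](C)C2=O | intermediate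
17 | phenylboronic acid | OB(O)c1ccccc1 | starting material
18 | methyl (3R)-3-[(2S,3R)-7-methoxy-2,3-dimethyl-4-oxo-5-(triisopropylsilyloxy)chroman-8-yl]-3-phenylpropanoate | COc1cc(O[Si](C(C)C)(C(C)C)C(C)C)c2c(c1[C@H](CC(=O)OC)c1ccccc1)O[C@@H](C)[C@@H](C)C2=O | intermediate
19 | methyl (3R)-3-[(2S,3R)-5-hydroxy-7-methoxy-2,3-dimethyl-4-oxochroman-8-yl]-3-phenylpropanoate | COc1cc(O)c2c(c1[C@H](CC(=O)OC)c1ccccc1)O[C@@H](C)[C@@H](C)C2=O | intermediate
20 | methyl (3R)-3-[(2S,3R)-5-hydroxy-6-iodo-7-methoxy-2,3-dimethyl-4-oxochroman-8-yl]-3-phenylpropanoate | COc1c(I)c(O)c2c(c1[C@H](CC(=O)OC)c1ccccc1)O[C@@H](C)[C@@H](C)C2=O | intermediate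
21 | tributyl(3-methylbut-2-enyl)stannane | CCCC[Sn](CCCC)(CCCC)CC=C(C)C | starting material
22 | methyl (3R)-3-[(2S,3R)-5-hydroxy-7-methoxy-2,3-dimethyl-6-(3-methylbut-2-enyl)-4-oxochroman-8-yl]-3-phenylpropanoate | COc1c(CC=C(C)C)c(O)c2c(c1[C@H](CC(=O)OC)c1ccccc1)O[C@@H](C)[C@@H](C)C2=O | intermediate
23 | trimethyltin hydroxide | C[Sn](C)(C)O | starting material
24 | trimethylstannyl (3R)-3-[(2S,3R)-5-hydroxy-7-methoxy-2,3-dimethyl-6-(3-methylbut-2-enyl)-4-oxochroman-8-yl]-3-phenylpropanoate | COc1c(CC=C(C)C)c(O)c2c(c1[C@H](CC(=O)O[Sn](C)(C)C)c1ccccc1)O[C@@H](C)[C@@H](C)C2=O | intermediate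
25 | (3R)-3-[(2S,3R)-5-hydroxy-7-methoxy-2,3-dimethyl-6-(3-methylbut-2-enyl)-4-oxochroman-8-yl]-3-phenylpropanoic acid | COc1c(CC=C(C)C)c(O)c2c(c1[C@H](CC(=O)O)c1ccccc1)O[C@@H](C)[C@@H](C)C2=O | target

Total step count: 12. Longest linear sequence: 12 steps (1 to 25).

Steps most likely to fail

Step 5. Three things may go wrong: hydride migration from the C3 methyl to the carbenoid carbon, attack of the O1 lone pair on the carbenoid, or weak discrimination between the two methylene hydrogens.
- The fallback closes ring C at the O1–C2 bond instead, by an aldol addition followed by a Mitsunobu cyclisation. It sets out from 3.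
- Silylation of one phenol (TIPSCl, imidazole, DMF) should give 1-[2-hydroxy-4-methoxy-6-(triisopropylsilyloxy)phenyl]propan-1-one F1.
- Enolisation with (c-C6H11)2BCl (2.2 equiv, the first equivalent masking the phenol as its borinate) and Et3N gives the E boron enolate. This adds to acetaldehyde to give the racemic anti aldol after oxidative work-up at pH 7.
- Chromatography on a chiral phase separates (2R,3R)-3-hydroxy-1-[2-hydroxy-4-methoxy-6-(triisopropylsilyloxy)phenyl]-2-methylbutan-1-one F2 from its (2S,3S) enantiomer F3.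
- Mitsunobu cyclisation of F2 (PPh3, DIAD, THF, 0 °C) lets the phenol displace the activated carbinol oxygen with inversion. This turns the anti aldol into the cis chromanone and comes back to the route at 12.

Step 8. Carbometalation of an enoate whose beta carbon bears an electron-rich, doubly ortho-substituted aryl group may be slow, and facial selectivity may be poor.
- The fallback makes the C8–C bond with the arene as nucleophile and sets the centre by hydrogenation. It sets out from 12 and bypasses 14 and 16.
- Palladium-catalysed trans-hydroarylation of methyl phenylpropiolate (Pd(OAc)2, CF3CO2H/CH2Cl2, rt; Fujiwara hydroarylation) at the less shielded C8 should give methyl (Z)-3-[(2S,3R)-7-methoxy-2,3-dimethyl-4-oxo-5-(triisopropylsilyloxy)chroman-8-yl]-3-phenylprop-2-enoate F4.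
- Asymmetric hydrogenation of this geometrically defined beta,beta-diaryl acrylate follows ([Ir(cod)((S)-tBu-PHOX)]BArF or its antipode, H2, CH2Cl2, rt). No other alkene is present at this stage. It comes back to the route at 18.

Step 11. Allyl transposition on palladium may deliver the tertiary terminus, transmetalation of the bulky stannane at the crowded C6 iodide may be slow, and protodeiodination may compete.
- The fallback builds the prenyl group in two stages and sets out from 20.
- Stille coupling with allyltributylstannane (Pd(PPh3)4, DMF, 80 °C), for which transposition is degenerate, should give methyl (3R)-3-[(2S,3R)-5-hydroxy-7-methoxy-2,3-dimethyl-4-oxo-6-(prop-2-enyl)chroman-8-yl]-3-phenylpropanoate F5.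
- Cross metathesis with excess 2-methylbut-2-ene (second-generation Grubbs catalyst, CH2Cl2, 40 °C) then caps the terminal alkene and comes back to the route at 22.

Further compounds
F1 | step 5 | 1-[2-hydroxy-4-methoxy-6-(triisopropylsilyloxy)phenyl]propan-1-one | CCC(=O)c1c(O)cc(OC)cc1O[Si](C(C)C)(C(C)C)C(C)C
F2 | step 5 | (2R,3R)-3-hydroxy-1-[2-hydroxy-4-methoxy-6-(triisopropylsilyloxy)phenyl]-2-methylbutan-1-one | O[C@H](C)[C@@H](C)C(=O)c1c(O)cc(OC)cc1O[Si](C(C)C)(C(C)C)C(C)C
F3 | step 5 | (2S,3S)-3-hydroxy-1-[2-hydroxy-4-methoxy-6-(triisopropylsilyloxy)phenyl]-2-methylbutan-1-one | O[C@@H](C)[C@H](C)C(=O)c1c(O)cc(OC)cc1O[Si](C(C)C)(C(C)C)C(C)C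
F4 | step 8 | methyl (Z)-3-[(2S,3R)-7-methoxy-2,3-dimethyl-4-oxo-5-(triisopropylsilyloxy)chroman-8-yl]-3-phenylprop-2-enoate | COC(=O)/C=C(/c1ccccc1)c1c(OC)cc(O[Si](C(C)C)(C(C)C)C(C)C)c2c1O[C@@H](C)[C@@H](C)C2=O
F5 | step 11 | methyl (3R)-3-[(2S,3R)-5-hydroxy-7-methoxy-2,3-dimethyl-4-oxo-6-(prop-2-enyl)chroman-8-yl]-3-phenylpropanoate | COc1c(CC=C)c(O)c2c(c1[C@H](CC(=O)OC)c1ccccc1)O[C@@H](C)[C@@H](C)C2=O
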